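**Retrosynthetic overview**
1. The γ-lactone is closed last: its C–O bond is made with inversion at C2 of the cycloheptane, by attack of the tert-butyl ester carbonyl on a triflate; the isobutyrate comes from acylation of the neighbouring secondary alcohol.
2. The three new stereocentres of the seven-membered ring are relayed from the OTBS-bearing carbon in this order: anti α-hydroxylation, hydroxyl-directed ketone reduction, hydrogenation on the face opposite a silylated tertiary OH.
3. The seven-membered ring comes from a two-carbon ring expansion of cyclopentanone 6 with ynone 9 (enamine (2+2) cycloaddition, then cyclobutene opening). It makes C3–C4 and C5–C6 of the cycloheptadiene and cleaves C3–C4 of the five-membered ring, whose three stereocentres are kept. The enabling feature: in 6 the carbonyl carbon C3 sits between a free CH2 (C4) and the blocked OTBS carbon C2, so only the C3=C4 enamine forms; in the derived bicyclo[3.2.0]hept-6-ene the amino group on C1 and the acyl group on C7 make a push–pull cyclobutene that opens at the C1–C5 bond.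
4. Cyclopentanone 6 comes from cyclopent-2-en-1-one by a catalytic asymmetric Mukaiyama–Michael addition and a Rubottom oxidation.
5. Ring order: cyclopentane (bought), cycloheptane (step 5), lactone (step 12).

Key step: step 5

Remark: 13 is written as one enol tautomer of the 1,3-diketone, and the (R)-oxazaborolidine is taken as the catalyst antipode that gives the 1R adduct 4 (its mirror image is used if the sense is opposite).

**Route**

Step 1
Reactants: 1 tert-butyl propanoate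
Product: 2 (E)-tert-butyl[(1-tert-butoxyprop-1-en-1-yl)oxy]dimethylsilane
Conditions: LiN(iPr)2, THF, −78 °C; TBSCl, DMPU, −78 °C → rt
Reagents that add atoms: tert-butyldimethylsilyl chloride, CC(C)(C)[Si](C)(C)Cl
Why: Kinetic ester enolisation in THF and O-silylation should give the E ketene silyl acetal (methyl trans to OSi), the geometry needed for the anti Michael adduct.

Step 2
Reactants: 2 (E)-tert-butyl[(1-tert-butoxyprop-1-en-1-yl)oxy]dimethylsilane; 3 cyclopent-2-en-1-one
Product: 4 tert-butyl (2R)-2-[(1R)-3-[(tert-butyldimethylsilyl)oxy]cyclopent-2-en-1-yl]propanoate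
Conditions: (R)-3,3-diphenyl-1-(o-tolyl)tetrahydro-1H,3H-pyrrolo[1,2-c][1,3,2]oxazaborole·HNTf2 (10 mol%), Ph3PO, toluene, −40 °C
Reagents that add atoms: none
Why: Mukaiyama–Michael addition under a chiral oxazaborolidinium Lewis acid: the catalyst selects one enone face (ring stereocentre), the open antiperiplanar transition state of the E acetal should give the anti ring/α-methyl relationship, and silyl transfer fixes the enol ether position for step 3.

Step 3
Reactants: 4 tert-butyl (2R)-2-[(1R)-3-[(tert-butyldimethylsilyl)oxy]cyclopent-2-en-1-yl]propanoate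
Product: 6 tert-butyl (2R)-2-[(1S,2S)-2-[(tert-butyldimethylsilyl)oxy]-3-oxocyclopentyl]propanoate, via silyloxy epoxide 5 (not isolated)
Conditions: mCPBA, NaHCO3, hexane/CH2Cl2, −15 °C → rt
Reagents that add atoms: mCPBA, OOC(=O)c1cccc(Cl)c1
Why: Rubottom oxidation: epoxidation anti to the C1 side chain, ring opening and 1,4-silyl shift should give the α-silyloxy ketone with oxygen trans to the side chain, which is also the stable arrangement at this epimerisable centre.

Step 4
Reactants: 7 trimethyl(prop-1-yn-1-yl)silane; 8 (E)-but-2-enoyl chloride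
Product: 9 (E)-hept-5-en-2-yn-4-one
Conditions: AlCl3, CH2Cl2, −20 → 0 °C
Reagents that add atoms: none
Why: Friedel–Crafts-type ipso-acylation of the alkynylsilane gives the ynone in one step with the E alkene of the acid chloride retained.

Step 5
Reactants: 6 tert-butyl (2R)-2-[(1S,2S)-2-[(tert-butyldimethylsilyl)oxy]-3-oxocyclopentyl]propanoate; 9 (E)-hept-5-en-2-yn-4-one
Product: 13 tert-butyl (2R)-2-[(1S,2S)-4-[(E)-but-2-enoyl]-2-[(tert-butyldimethylsilyl)oxy]-3-hydroxy-5-methylcyclohepta-3,5-dien-1-yl]propanoate (enol form of the 1,3-diketone), via enamine 10 (not isolated), via aminocyclobutene 11 (not isolated), via dienaminone 12 (not isolated)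
Conditions: pyrrolidine, TsOH·H2O (cat.), PhH, reflux (−H2O); then 9, MeCN, 0 → 60 °C; then AcOH/NaOAc/H2O, rt
Reagents that add atoms: water, O
Why: Pyrrolidine condenses toward the free methylene C4 of 6 to give enamine 10, whose β-carbon adds to the methyl-bearing alkyne carbon of 9; the zwitterion closes onto the iminium carbon to the 1-amino-7-acyl bicyclo[3.2.0]hept-6-ene 11, which opens at the former C3–C4 bond to dienaminone 12, and mild aqueous acid frees diketone 13. The closest known reaction is the two-carbon ring enlargement of cyclic ketone enamines with acetylenic esters and ketones. The four-membered ring closes stepwise (Michael addition, then Mannich-type closure of the vinyl anion on the iminium carbon), and the seven-membered ring arises by ring opening of the push–pull cyclobutene, not by a cyclisation. No stereocentre is created; C1, C2 and the propanoate α-carbon of 6 lie outside the reacting atoms and are kept. The step needs enamine regiochemistry (secured by the OTBS group on C2, which disfavours the tetrasubstituted enamine), attack at the ynone rather than the enone end of 9 (the sp carbon is the better acceptor) and the orientation that puts the acyl group next to the old carbonyl carbon (the enamine carbon bonds β to the carbonyl).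

Step 6
Reactants: 13 tert-butyl (2R)-2-[(1S,2S)-4-[(E)-but-2-enoyl]-2-[(tert-butyldimethylsilyl)oxy]-3-hydroxy-5-methylcyclohepta-3,5-dien-1-yl]propanoate
Product: 14 tert-butyl (2R)-2-[(1S,2S,4R)-4-[(E)-but-2-enoyl]-2-[(tert-butyldimethylsilyl)oxy]-4-hydroxy-5-methyl-3-oxocyclohept-5-en-1-yl]propanoate
Conditions: dimethyldioxirane (1.05 equiv), acetone/CH2Cl2, −78 → −40 °C
Reagents that add atoms: dimethyldioxirane, CC1(C)OO1
Why: Electrophilic α-hydroxylation of the enolised 1,3-diketone; oxygen should be delivered to the enol face anti to the allylic OTBS group on C2, which sets the quaternary carbinol centre.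

Step 7
Reactants: 14 tert-butyl (2R)-2-[(1S,2S,4R)-4-[(E)-but-2-enoyl]-2-[(tert-butyldimethylsilyl)oxy]-4-hydroxy-5-methyl-3-oxocyclohept-5-en-1-yl]propanoate
Product: 15 tert-butyl (2R)-2-[(1S,2S,3S,4S)-4-[(E)-but-2-enoyl]-2-[(tert-butyldimethylsilyl)oxy]-3,4-dihydroxy-5-methylcyclohept-5-en-1-yl]propanoate
Conditions: Me4NBH(OAc)3, MeCN/AcOH, −35 °C
Reagents that add atoms: none
Why: Hydroxyl-directed triacetoxyborohydride reduction (Evans–Saksena type): hydride is delivered to the ring ketone from the face of the tertiary OH, which is also the face anti to OTBS, giving the trans diol; the conjugated ketone is less electrophilic and should be spared.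

Step 8
Reactants: 15 tert-butyl (2R)-2-[(1S,2S,3S,4S)-4-[(E)-but-2-enoyl]-2-[(tert-butyldimethylsilyl)oxy]-3,4-dihydroxy-5-methylcyclohept-5-en-1-yl]propanoate
Product: 16 tert-butyl (2R)-2-[(1S,2S,3S,4S)-4-[(E)-but-2-enoyl]-2-[(tert-butyldimethylsilyl)oxy]-4-hydroxy-5-methyl-3-[(2-methylpropanoyl)oxy]cyclohept-5-en-1-yl]propanoate
Conditions: (iPrCO)2O, Et3N, DMAP (cat.), CH2Cl2, 0 °C → rt
Reagents that add atoms: 2-methylpropanoic anhydride, CC(C)C(=O)OC(=O)C(C)C
Why: DMAP-catalysed acylation takes the secondary alcohol and leaves the tertiary one untouched.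

Step 9
Reactants: 16 tert-butyl (2R)-2-[(1S,2S,3S,4S)-4-[(E)-but-2-enoyl]-2-[(tert-butyldimethylsilyl)oxy]-4-hydroxy-5-methyl-3-[(2-methylpropanoyl)oxy]cyclohept-5-en-1-yl]propanoate
Product: 17 tert-butyl (2R)-2-[(1S,2S,3S,4S)-4-[(E)-but-2-enoyl]-2-[(tert-butyldimethylsilyl)oxy]-5-methyl-3-[(2-methylpropanoyl)oxy]-4-[(trimethylsilyl)oxy]cyclohept-5-en-1-yl]propanoate
Conditions: TMSOTf, 2,6-lutidine, CH2Cl2, −78 °C
Reagents that add atoms: trimethylsilyl triflate, C[Si](C)(C)OS(=O)(=O)C(F)(F)F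
Why: Silylation of the tertiary alcohol stops it from directing the hydrogenation to its own face and adds bulk to that face.

Step 10
Reactants: 17 tert-butyl (2R)-2-[(1S,2S,3S,4S)-4-[(E)-but-2-enoyl]-2-[(tert-butyldimethylsilyl)oxy]-5-methyl-3-[(2-methylpropanoyl)oxy]-4-[(trimethylsilyl)oxy]cyclohept-5-en-1-yl]propanoate
Product: 18 tert-butyl (2R)-2-[(1S,2S,3S,4S,5S)-4-[(E)-but-2-enoyl]-2-[(tert-butyldimethylsilyl)oxy]-5-methyl-3-[(2-methylpropanoyl)oxy]-4-[(trimethylsilyl)oxy]cycloheptyl]propanoate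
Conditions: H2 (1 atm), [Ir(cod)(PCy3)(py)]PF6 (5 mol%), CH2Cl2, 0 °C
Reagents that add atoms: none
Why: Homogeneous hydrogenation of the trisubstituted ring alkene, directed by the ketone and ester carbonyls on the face opposite the OTMS group, should set the methyl centre cis to the silyloxy group; the electron-poor enone C=C reacts more slowly with the cationic iridium catalyst.

Step 11
Reactants: 18 tert-butyl (2R)-2-[(1S,2S,3S,4S,5S)-4-[(E)-but-2-enoyl]-2-[(tert-butyldimethylsilyl)oxy]-5-methyl-3-[(2-methylpropanoyl)oxy]-4-[(trimethylsilyl)oxy]cycloheptyl]propanoate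
Product: 19 tert-butyl (2R)-2-[(1S,2S,3S,4S,5S)-4-[(E)-but-2-enoyl]-2,4-dihydroxy-5-methyl-3-[(2-methylpropanoyl)oxy]cycloheptyl]propanoate
Conditions: HF·pyridine, THF, 0 °C → rt
Reagents that add atoms: none
Why: Fluoride-driven cleavage of both silyl ethers under buffered acidic conditions that leave the tert-butyl ester, the isobutyrate and the enone intact.

Step 12
Reactants: 19 tert-butyl (2R)-2-[(1S,2S,3S,4S,5S)-4-[(E)-but-2-enoyl]-2,4-dihydroxy-5-methyl-3-[(2-methylpropanoyl)oxy]cycloheptyl]propanoate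
Product: 21 (3R,3aS,6S,7S,8S,8aR)-7-[(E)-but-2-enoyl]-7-hydroxy-3,6-dimethyl-2-oxooctahydro-2H-cyclohepta[b]furan-8-yl 2-methylpropanoate, via triflate 20 (not isolated)
Conditions: Tf2O, 2,6-lutidine, CH2Cl2, −78 → 0 °C
Reagents that add atoms: none
Why: The secondary alcohol is triflated selectively and displaced intramolecularly (SN2, 5-exo-tet) by the carbonyl oxygen of the trans tert-butyl ester, with loss of isobutene; inversion at C2 gives the cis-fused lactone.

**Compound list**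
1 | tert-butyl propanoate | CCC(=O)OC(C)(C)C | starting material
2 | (E)-tert-butyl[(1-tert-butoxyprop-1-en-1-yl)oxy]dimethylsilane | C/C=C(/O[Si](C)(C)C(C)(C)C)OC(C)(C)C | intermediate
3 | cyclopent-2-en-1-one | O=C1C=CCC1 | starting material
4 | tert-butyl (2R)-2-[(1R)-3-[(tert-butyldimethylsilyl)oxy]cyclopent-2-en-1-yl]propanoate | C[C@@H](C(=O)OC(C)(C)C)[C@H]1C=C(O[Si](C)(C)C(C)(C)C)CC1 | intermediate
5 | silyloxy epoxide of 4 (epoxide anti to the side chain) | C[C@@H](C(=O)OC(C)(C)C)[C@H]1[C@@H]2O[C@]2(O[Si](C)(C)C(C)(C)C)CC1 | intermediate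
6 | tert-butyl (2R)-2-[(1S,2S)-2-[(tert-butyldimethylsilyl)oxy]-3-oxocyclopentyl]propanoate | C[C@@H](C(=O)OC(C)(C)C)[C@H]1[C@H](O[Si](C)(C)C(C)(C)C)C(=O)CC1 | intermediate
7 | trimethyl(prop-1-yn-1-yl)silane | CC#C[Si](C)(C)C | starting material
8 | (E)-but-2-enoyl chloride | C/C=C/C(Cl)=O | starting material
9 | (E)-hept-5-en-2-yn-4-one | CC#CC(=O)/C=C/C | intermediate
10 | tert-butyl (2R)-2-[(1S,2S)-2-[(tert-butyldimethylsilyl)oxy]-3-(pyrrolidin-1-yl)cyclopent-3-en-1-yl]propanoate | C[C@@H](C(=O)OC(C)(C)C)[C@H]1[C@H](O[Si](C)(C)C(C)(C)C)C(N2CCCC2)=CC1 | intermediate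
11 | tert-butyl (2R)-2-[7-[(E)-but-2-enoyl]-2-[(tert-butyldimethylsilyl)oxy]-6-methyl-1-(pyrrolidin-1-yl)bicyclo[3.2.0]hept-6-en-3-yl]propanoate | C[C@@H](C(=O)OC(C)(C)C)[C@H]1[C@H](O[Si](C)(C)C(C)(C)C)[C@@]2(N3CCCC3)C(C(=O)/C=C/C)=C(C)[C@H]2C1 | intermediate
12 | tert-butyl (2R)-2-[(1S,2S)-4-[(E)-but-2-enoyl]-2-[(tert-butyldimethylsilyl)oxy]-5-methyl-3-(pyrrolidin-1-yl)cyclohepta-3,5-dien-1-yl]propanoate | C1(N2CCCC2)=C(C(=O)/C=C/C)C(C)=CC[C@@H]([C@@H](C)C(=O)OC(C)(C)C)[C@@H]1O[Si](C)(C)C(C)(C)C | intermediate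
13 | tert-butyl (2R)-2-[(1S,2S)-4-[(E)-but-2-enoyl]-2-[(tert-butyldimethylsilyl)oxy]-3-hydroxy-5-methylcyclohepta-3,5-dien-1-yl]propanoate | OC1=C(C(=O)/C=C/C)C(C)=CC[C@@H]([C@@H](C)C(=O)OC(C)(C)C)[C@@H]1O[Si](C)(C)C(C)(C)C | intermediate
14 | tert-butyl (2R)-2-[(1S,2S,4R)-4-[(E)-but-2-enoyl]-2-[(tert-butyldimethylsilyl)oxy]-4-hydroxy-5-methyl-3-oxocyclohept-5-en-1-yl]propanoate | C/C=C/C(=O)[C@]1(O)C(C)=CC[C@@H]([C@@H](C)C(=O)OC(C)(C)C)[C@H](O[Si](C)(C)C(C)(C)C)C1=O | intermediate
15 | tert-butyl (2R)-2-[(1S,2S,3S,4S)-4-[(E)-but-2-enoyl]-2-[(tert-butyldimethylsilyl)oxy]-3,4-dihydroxy-5-methylcyclohept-5-en-1-yl]propanoate | C/C=C/C(=O)[C@]1(O)C(C)=CC[C@@H]([C@@H](C)C(=O)OC(C)(C)C)[C@H](O[Si](C)(C)C(C)(C)C)[C@@H]1O | intermediate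
16 | tert-butyl (2R)-2-[(1S,2S,3S,4S)-4-[(E)-but-2-enoyl]-2-[(tert-butyldimethylsilyl)oxy]-4-hydroxy-5-methyl-3-[(2-methylpropanoyl)oxy]cyclohept-5-en-1-yl]propanoate | C/C=C/C(=O)[C@]1(O)C(C)=CC[C@@H]([C@@H](C)C(=O)OC(C)(C)C)[C@H](O[Si](C)(C)C(C)(C)C)[C@@H]1OC(=O)C(C)C | intermediate
17 | tert-butyl (2R)-2-[(1S,2S,3S,4S)-4-[(E)-but-2-enoyl]-2-[(tert-butyldimethylsilyl)oxy]-5-methyl-3-[(2-methylpropanoyl)oxy]-4-[(trimethylsilyl)oxy]cyclohept-5-en-1-yl]propanoate | C/C=C/C(=O)[C@]1(O[Si](C)(C)C)C(C)=CC[C@@H]([C@@H](C)C(=O)OC(C)(C)C)[C@H](O[Si](C)(C)C(C)(C)C)[C@@H]1OC(=O)C(C)C | intermediate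
18 | tert-butyl (2R)-2-[(1S,2S,3S,4S,5S)-4-[(E)-but-2-enoyl]-2-[(tert-butyldimethylsilyl)oxy]-5-methyl-3-[(2-methylpropanoyl)oxy]-4-[(trimethylsilyl)oxy]cycloheptyl]propanoate | C/C=C/C(=O)[C@]1(O[Si](C)(C)C)[C@@H](C)CC[C@@H]([C@@H](C)C(=O)OC(C)(C)C)[C@H](O[Si](C)(C)C(C)(C)C)[C@@H]1OC(=O)C(C)C | intermediate
19 | tert-butyl (2R)-2-[(1S,2S,3S,4S,5S)-4-[(E)-but-2-enoyl]-2,4-dihydroxy-5-methyl-3-[(2-methylpropanoyl)oxy]cycloheptyl]propanoate | C/C=C/C(=O)[C@]1(O)[C@@H](C)CC[C@@H]([C@@H](C)C(=O)OC(C)(C)C)[C@H](O)[C@@H]1OC(=O)C(C)C | intermediate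
20 | 2-O-triflate of 19 | C/C=C/C(=O)[C@]1(O)[C@@H](C)CC[C@@H]([C@@H](C)C(=O)OC(C)(C)C)[C@H](OS(=O)(=O)C(F)(F)F)[C@@H]1OC(=O)C(C)C | intermediate
21 | (3R,3aS,6S,7S,8S,8aR)-7-[(E)-but-2-enoyl]-7-hydroxy-3,6-dimethyl-2-oxooctahydro-2H-cyclohepta[b]furan-8-yl 2-methylpropanoate | C/C=C/C(=O)[C@]1(O)[C@@H](C)CC[C@@H]2[C@@H](OC(=O)[C@@H]2C)[C@@H]1OC(=O)C(C)C | target

**Step count and risks**

Total step count: 12. Longest linear sequence: 11 steps (steps 1–3 and 5–12); step 4 is a one-step branch.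

Steps most likely to fail:

Step 5. The enamine may add to the enone end of 9, the addition to the β-methyl ynone may stall, or the hindered α-silyloxy ketone may form its enamine slowly. The fallback sets out from 6. Kinetic deprotonation (LiN(iPr)2, TMSCl, −78 °C) gives tert-butyl (2R)-2-[(1S,2S)-2-[(tert-butyldimethylsilyl)oxy]-3-[(trimethylsilyl)oxy]cyclopent-3-en-1-yl]propanoate F1. An acid-catalysed (2+2) cycloaddition of this silyl enol ether with 9 (HNTf2 cat., or EtAlCl2, CH2Cl2, −78 °C) gives the 1-(trimethylsilyloxy)bicyclo[3.2.0]hept-6-ene F2. Et3N·3HF then frees the bridgehead alkoxide, which opens the four-membered ring by a vinylogous retro-aldol reaction; the fallback comes back at 13.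

Step 10. The crotonyl C=C may be reduced together with the ring alkene. The fallback sets out from 17 and accepts this: prolonged hydrogenation with the same iridium catalyst, finished over Pd/C if needed, gives the butanoyl analogue F3. HF·pyridine gives the diol F4, and Tf2O/2,6-lutidine closes the lactone to the butanoyl analogue of the target F5. Dehydrogenation of the ketone with IBX (DMSO, 65 °C) can only occur on the chain side, because the ring-side α-carbon is quaternary; it restores the E enone and comes back at 21. This fallback does not correct hydrogen delivery to the wrong ring face.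

Step 12. The triflate may eliminate toward the enol ester, or the neighbouring isobutyrate may migrate before displacement. The fallback sets out from 19. MsCl/Et3N gives the secondary mesylate F6, TFA/CH2Cl2 cleaves the tert-butyl ester to the mesyloxy acid F7, and Cs2CO3 in DMF at 50 °C makes the free carboxylate displace the mesylate with inversion; it comes back at 21.

Further compounds
F1 | step 5 | tert-butyl (2R)-2-[(1S,2S)-2-[(tert-butyldimethylsilyl)oxy]-3-[(trimethylsilyl)oxy]cyclopent-3-en-1-yl]propanoate | C[C@@H](C(=O)OC(C)(C)C)[C@H]1[C@H](O[Si](C)(C)C(C)(C)C)C(O[Si](C)(C)C)=CC1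
F2 | step 5 | tert-butyl (2R)-2-[7-[(E)-but-2-enoyl]-2-[(tert-butyldimethylsilyl)oxy]-6-methyl-1-[(trimethylsilyl)oxy]bicyclo[3.2.0]hept-6-en-3-yl]propanoate | C[C@@H](C(=O)OC(C)(C)C)[C@H]1[C@H](O[Si](C)(C)C(C)(C)C)[C@@]2(O[Si](C)(C)C)C(C(=O)/C=C/C)=C(C)[C@H]2C1
F3 | step 10 | tert-butyl (2R)-2-[(1S,2S,3S,4S,5S)-4-butanoyl-2-[(tert-butyldimethylsilyl)oxy]-5-methyl-3-[(2-methylpropanoyl)oxy]-4-[(trimethylsilyl)oxy]cycloheptyl]propanoate | CCCC(=O)[C@]1(O[Si](C)(C)C)[C@@H](C)CC[C@@H]([C@@H](C)C(=O)OC(C)(C)C)[C@H](O[Si](C)(C)C(C)(C)C)[C@@H]1OC(=O)C(C)C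
F4 | step 10 | tert-butyl (2R)-2-[(1S,2S,3S,4S,5S)-4-butanoyl-2,4-dihydroxy-5-methyl-3-[(2-methylpropanoyl)oxy]cycloheptyl]propanoate | CCCC(=O)[C@]1(O)[C@@H](C)CC[C@@H]([C@@H](C)C(=O)OC(C)(C)C)[C@H](O)[C@@H]1OC(=O)C(C)C
F5 | step 10 | (3R,3aS,6S,7S,8S,8aR)-7-butanoyl-7-hydroxy-3,6-dimethyl-2-oxooctahydro-2H-cyclohepta[b]furan-8-yl 2-methylpropanoate | CCCC(=O)[C@]1(O)[C@@H](C)CC[C@@H]2[C@@H](OC(=O)[C@@H]2C)[C@@H]1OC(=O)C(C)C
F6 | step 12 | tert-butyl (2R)-2-[(1S,2S,3S,4S,5S)-4-[(E)-but-2-enoyl]-4-hydroxy-2-(methanesulfonyloxy)-5-methyl-3-[(2-methylpropanoyl)oxy]cycloheptyl]propanoate | C/C=C/C(=O)[C@]1(O)[C@@H](C)CC[C@@H]([C@@H](C)C(=O)OC(C)(C)C)[C@H](OS(C)(=O)=O)[C@@H]1OC(=O)C(C)C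
F7 | step 12 | (2R)-2-[(1S,2S,3S,4S,5S)-4-[(E)-but-2-enoyl]-4-hydroxy-2-(methanesulfonyloxy)-5-methyl-3-[(2-methylpropanoyl)oxy]cycloheptyl]propanoic acid | C/C=C/C(=O)[C@]1(O)[C@@H](C)CC[C@@H]([C@@H](C)C(O)=O)[C@H](OS(C)(=O)=O)[C@@H]1OC(=O)C(C)C
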